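**Retrosynthetic overview** (f = farnesyl/biogenetic carbon numbering)
1. Esters last: the angelate goes on O–C5 by Yamaguchi acylation and the (S)-2-methylbutanoate comes from anti-opening of cis-epoxide 17 at the unhindered C4, which leads back to dienone 16.
2. 16 ⇒ nor-ketone 13 by enone transposition (dehydrogenation, MeLi, oxidative 1,3-shift).
3. 13 ⇒ 11-membered trienone 11 by one transannular cationic cascade: f1–f6, then f2–f7. These are the bonds, order and polarity of the humulyl → himachalyl → longipinyl sequence, with the Lewis-acid-bound enone standing in for the f1–f3 allyl cation.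
4. 11 ⇒ keto-aldehyde 9 (macro-aldol closure of the humulane ring) ⇒ allylic bromide 3 (from sulcatone) + alkynol 6 (from hydroxypivaldehyde).
5. Ring order: 11-membered ring; then the six- and seven-membered rings together (f1–f6); then the cyclobutane (f2–f7) in the same flask.

Conventions and assumption: tricyclic compounds carry tricyclo[5.4.0.0^2,8]undecane locants (f1–f11 = C7, C8, C9, C10, C11, C1, C2, C3, C4, C5, C6). Hydroxypivaldehyde 4 is bought as its dimer, which gives the monomer in methanol.

**Step 1**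
Reactants: 1 6-methylhept-5-en-2-one
Product: 2 (E)-7-hydroxy-6-methylhept-5-en-2-one
Conditions: SeO2 (0.3 equiv), t-BuOOH (2.5 equiv), salicylic acid (0.1 equiv), CH2Cl2, 0 °C → rt
Reagents that add atoms: tert-butyl hydroperoxide CC(C)(C)OO; selenium dioxide O=[Se]=O (oxygen carrier)
Why: Riley–Sharpless allylic hydroxylation (ene reaction, then [2,3]-shift) oxidises the (E)-methyl of the gem-dimethyl alkene, which fixes the trisubstituted E geometry needed in step 8.

**Step 2**
Reactants: 2 (E)-7-hydroxy-6-methylhept-5-en-2-one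
Product: 3 (E)-7-bromo-6-methylhept-5-en-2-one
Conditions: PBr3 (0.4 equiv), Et2O, −10 °C
Reagents that add atoms: phosphorus tribromide BrP(Br)Br
Why: SN2 bromination of the primary allylic alcohol through its phosphite ester keeps the E geometry and leaves the ketone alone.

**Step 3**
Reactants: 4 3-hydroxy-2,2-dimethylpropanal
Product: 6 2,2-dimethylbut-3-yn-1-ol, via diazoalkene 5 (not isolated)
Conditions: dimethyl (1-diazo-2-oxopropyl)phosphonate (1.2 equiv), K2CO3 (2 equiv), MeOH, 0 °C → rt
Reagents that add atoms: Bestmann–Ohira reagent CC(=O)C(=[N+]=[N-])P(=O)(OC)OC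
Why: Ohira–Bestmann (Seyferth–Gilbert) homologation converts the non-enolisable aldehyde into the terminal alkyne by olefination to the diazoalkene, loss of N2 and 1,2-hydrogen shift, and tolerates the free neopentyl alcohol.

**Step 4**
Reactants: 3 (E)-7-bromo-6-methylhept-5-en-2-one; 6 2,2-dimethylbut-3-yn-1-ol
Product: 7 (E)-11-hydroxy-6,10,10-trimethylundec-5-en-8-yn-2-one
Conditions: CuI (10 mol %), NaI (0.2 equiv), K2CO3 (1.5 equiv), DMF, rt
Reagents that add atoms: none
Why: Copper-acetylide SN2 alkynylation of the primary allylic bromide gives the skipped enyne with the E alkene retained; ketone and alcohol are inert to carbonate.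

**Step 5**
Reactants: 7 (E)-11-hydroxy-6,10,10-trimethylundec-5-en-8-yn-2-one
Product: 8 (5E,8Z)-11-hydroxy-6,10,10-trimethylundeca-5,8-dien-2-one
Conditions: H2 (1 atm, 1.0 equiv uptake), Pd/CaCO3 poisoned with Pb(OAc)2, quinoline, EtOAc, rt
Reagents that add atoms: none
Why: Lindlar semi-hydrogenation (syn addition) gives the Z alkene that becomes the cis C4=C5 alkene of the seven-membered ring; the trisubstituted alkene and ketone are untouched.

**Step 6**
Reactants: 8 (5E,8Z)-11-hydroxy-6,10,10-trimethylundeca-5,8-dien-2-one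
Product: 9 (3Z,6E)-2,2,6-trimethyl-10-oxoundeca-3,6-dienal
Conditions: Dess–Martin periodinane (1.2 equiv), NaHCO3, CH2Cl2, 0 °C → rt
Reagents that add atoms: none
Why: Dess–Martin oxidation of the neopentyl primary alcohol gives an aldehyde with no α-hydrogen, so it can neither enolise nor move its Z alkene into conjugation.

**Step 7**
Reactants: 9 (3Z,6E)-2,2,6-trimethyl-10-oxoundeca-3,6-dienal
Product: 11 (2E,5Z,8E)-4,4,8-trimethylcycloundeca-2,5,8-trien-1-one, via macrocyclic aldol 10 (not isolated)
Conditions: Ba(OH)2·8H2O (0.5 equiv), EtOH, 50 °C, syringe-pump addition of 9 over 12 h (final 2 mM)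
Reagents that add atoms: none
Why: Intramolecular Claisen–Schmidt condensation (methyl-ketone enolate onto the non-enolisable aldehyde, then E1cB dehydration) closes the humulane-type ring under high dilution, helped by the gem-dimethyl group and two alkenes; the E enone is favoured because the Z isomer would put CMe2 cis to the carbonyl.

**Step 8**
Reactants: 11 (2E,5Z,8E)-4,4,8-trimethylcycloundeca-2,5,8-trien-1-one
Product: 13 (1R,2S,7R,8S)-2,6,6-trimethyltricyclo[5.4.0.0^2,8]undec-4-en-9-one, via himachalyl-type zwitterion 12 (not isolated)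
Conditions: 3,3-diphenyl-1-(o-tolyl)tetrahydro-1H,3H-pyrrolo[1,2-c][1,3,2]oxazaborole·AlBr3 (20 mol %, the enantiomer that delivers (1R,2S,7R,8S)-13), CH2Cl2, −78 °C, 2 h; Et3N quench at −78 °C
Reagents that add atoms: none
Why: Proposed new method: the Lewis-acid-bound s-trans enone acts as an oxygen-stabilised f1–f3 allyl cation, the f6=f7 alkene attacks f1 across the ring (macrocycle C9 onto C3) to give tertiary cation/enolate 12, and the enolate carbon f2 then bonds to f7 (C2–C8) before hydride shift or elimination; the closest known reactions are Lewis-acid and Gassman-type stepwise cationic [2+2] cycloadditions of enones or alkoxyallyl cations with trisubstituted alkenes and oxazaborolidinium-catalysed enantioselective [2+2] reactions; the relative configuration of C1, C2, C7 and C8 is forced by the E,E geometry and the two ring tethers, the absolute sense by the catalyst, and any shortfall in ee is purged in steps 12 and 13.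

**Step 9**
Reactants: 13 (1R,2S,7R,8S)-2,6,6-trimethyltricyclo[5.4.0.0^2,8]undec-4-en-9-one
Product: 14 (1R,2S,7R,8S)-2,6,6-trimethyltricyclo[5.4.0.0^2,8]undeca-4,10-dien-9-one
Conditions: IBX (2.2 equiv), 4-methoxypyridine N-oxide (2.2 equiv), DMSO, rt → 40 °C
Reagents that add atoms: none
Why: IBX α,β-dehydrogenation can only proceed through the C9–C10 enol, because the other α-carbon is a bridgehead, and gives the apoverbenone-type enone without touching a stereocentre.

**Step 10**
Reactants: 14 (1R,2S,7R,8S)-2,6,6-trimethyltricyclo[5.4.0.0^2,8]undeca-4,10-dien-9-one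
Product: 15 (1R,2S,7R,8S,9S)-2,6,6,9-tetramethyltricyclo[5.4.0.0^2,8]undeca-4,10-dien-9-ol
Conditions: CH3Li (1.3 equiv), Et2O, −78 °C; H2O
Reagents that add atoms: methyllithium [Li]C
Why: 1,2-Addition of methyllithium to the enone from the face of the CH bridge (C7), away from the methyl on C2, brings in the last carbon; the carbinol centre is destroyed in step 11, so its configuration does not matter.

**Step 11**
Reactants: 15 (1R,2S,7R,8S,9S)-2,6,6,9-tetramethyltricyclo[5.4.0.0^2,8]undeca-4,10-dien-9-ol
Product: 16 (1R,2R,7S,8R)-2,6,6,9-tetramethyltricyclo[5.4.0.0^2,8]undeca-4,9-dien-11-one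
Conditions: pyridinium chlorochromate, C5H5NH[CrO3Cl] (2.5 equiv), 4 Å MS, CH2Cl2, rt
Reagents that add atoms: pyridinium chlorochromate [O-][Cr](=O)(=O)Cl.c1cc[nH+]cc1
Why: Dauben–Babler oxidative 1,3-transposition of the tertiary allylic alcohol gives the verbenone-type enone (ketone at C11, methyl on C9) and leaves the skeletal stereocentres and the isolated cis alkene alone.

**Step 12**
Reactants: 16 (1R,2R,7S,8R)-2,6,6,9-tetramethyltricyclo[5.4.0.0^2,8]undeca-4,9-dien-11-one
Product: 17 (1R,2R,4R,5S,7S,8R)-4,5-epoxy-2,6,6,9-tetramethyltricyclo[5.4.0.0^2,8]undec-9-en-11-one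
Conditions: (S,S)-N,N'-bis(3,5-di-tert-butylsalicylidene)-1,2-cyclohexanediaminomanganese chloride (5 mol %), mCPBA (1.5 equiv), N-methylmorpholine N-oxide (5 equiv), CH2Cl2, −78 °C
Reagents that add atoms: mCPBA OOC(=O)c1cccc(Cl)c1
Why: Jacobsen–Katsuki epoxidation takes the electron-rich cis C4=C5 alkene and not the enone; because the tricycle has a near mirror plane through the seven-membered ring, the face (oxygen syn to bridgehead C8) must be set by the catalyst, the (S,S)-complex being expected from the side-on approach model with the CMe2 flank as the large group (antipode on hand), and the minor diastereomer, which also carries the minor enantiomer from step 8, is removed by chromatography.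

**Step 13**
Reactants: 17 (1R,2R,4R,5S,7S,8R)-4,5-epoxy-2,6,6,9-tetramethyltricyclo[5.4.0.0^2,8]undec-9-en-11-one; 18 (S)-2-methylbutanoic acid
Product: 19 (1R,2R,4S,5S,7S,8R)-5-hydroxy-2,6,6,9-tetramethyl-11-oxotricyclo[5.4.0.0^2,8]undec-9-en-4-yl (2S)-2-methylbutanoate
Conditions: 18 (5 equiv), Cs2CO3 (0.3 equiv), DMF, 80 °C
Reagents that add atoms: none
Why: Carboxylate SN2 opening of the epoxide with inversion at C4 (C5 is neopentyl and blocked by the adjacent CMe2) gives the trans hydroxy ester with the acyl group on the correct oxygen and with C4 and C5 both S; the buffered medium spares the enone and cyclobutane.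

**Step 14**
Reactants: 19 (1R,2R,4S,5S,7S,8R)-5-hydroxy-2,6,6,9-tetramethyl-11-oxotricyclo[5.4.0.0^2,8]undec-9-en-4-yl (2S)-2-methylbutanoate; 20 angelic acid
Product: 22 (1R,2R,4S,5S,7S,8R)-2,6,6,9-tetramethyl-4-{[(2S)-2-methylbutanoyl]oxy}-11-oxotricyclo[5.4.0.0^2,8]undec-9-en-5-yl (2Z)-2-methylbut-2-enoate, via mixed anhydride 21 (not isolated)
Conditions: 20 (3 equiv), 2,4,6-trichlorobenzoyl chloride (3 equiv), Et3N (6 equiv), toluene, rt, 2 h; then 19, 80 °C
Reagents that add atoms: none
Why: Yamaguchi-type acylation through the mixed anhydride, run without DMAP, esterifies the hindered neopentyl alcohol without Z → E isomerisation to the tiglate and touches no stereocentre.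

**Compound list**
1 | 6-methylhept-5-en-2-one | CC(=O)CCC=C(C)C | starting material
2 | (E)-7-hydroxy-6-methylhept-5-en-2-one | CC(=O)CC/C=C(\C)CO | intermediate
3 | (E)-7-bromo-6-methylhept-5-en-2-one | CC(=O)CC/C=C(\C)CBr | intermediate
4 | 3-hydroxy-2,2-dimethylpropanal (hydroxypivaldehyde) | CC(C)(CO)C=O | starting material
5 | 4-diazo-2,2-dimethylbut-3-en-1-ol (diazoalkene, not isolated) | OCC(C)(C)C=C=[N+]=[N-] | intermediate
6 | 2,2-dimethylbut-3-yn-1-ol | C#CC(C)(C)CO | intermediate
7 | (E)-11-hydroxy-6,10,10-trimethylundec-5-en-8-yn-2-one | CC(=O)CC/C=C(\C)CC#CC(C)(C)CO | intermediate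
8 | (5E,8Z)-11-hydroxy-6,10,10-trimethylundeca-5,8-dien-2-one | CC(=O)CC/C=C(\C)C/C=C\C(C)(C)CO | intermediate
9 | (3Z,6E)-2,2,6-trimethyl-10-oxoundeca-3,6-dienal | CC(=O)CC/C=C(\C)C/C=C\C(C)(C)C=O | intermediate
10 | (5Z,8E)-3-hydroxy-4,4,8-trimethylcycloundeca-5,8-dien-1-one (racemic aldol, not isolated) | O=C1CC(O)C(C)(C)/C=C\C/C(C)=C/CC1 | intermediate
11 | (2E,5Z,8E)-4,4,8-trimethylcycloundeca-2,5,8-trien-1-one | O=C1/C=C/C(C)(C)/C=C\C/C(C)=C/CC1 | intermediate
12 | cis-fused himachalyl-type zwitterion: tertiary cation at C2, enolate at C9, Lewis-acid bound (not isolated) | C1=CC[C+](C)[C@@H]2CCC([O-])=C[C@@H]2C1(C)C | intermediate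
13 | (1R,2S,7R,8S)-2,6,6-trimethyltricyclo[5.4.0.0^2,8]undec-4-en-9-one | C1=CC[C@@]2(C)[C@@H]3CCC(=O)[C@H]2[C@@H]3C1(C)C | intermediate
14 | (1R,2S,7R,8S)-2,6,6-trimethyltricyclo[5.4.0.0^2,8]undeca-4,10-dien-9-one | C1=CC[C@@]2(C)[C@@H]3C=CC(=O)[C@H]2[C@@H]3C1(C)C | intermediate
15 | (1R,2S,7R,8S,9S)-2,6,6,9-tetramethyltricyclo[5.4.0.0^2,8]undeca-4,10-dien-9-ol | C1=CC[C@@]2(C)[C@@H]3C=C[C@](C)(O)[C@H]2[C@@H]3C1(C)C | intermediate
16 | (1R,2R,7S,8R)-2,6,6,9-tetramethyltricyclo[5.4.0.0^2,8]undeca-4,9-dien-11-one | C1=CC[C@@]2(C)[C@@H]3C(=O)C=C(C)[C@H]2[C@@H]3C1(C)C | intermediate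
17 | (1R,2R,4R,5S,7S,8R)-4,5-epoxy-2,6,6,9-tetramethyltricyclo[5.4.0.0^2,8]undec-9-en-11-one | O1[C@@H]2[C@H]1C[C@@]3(C)[C@@H]4C(=O)C=C(C)[C@H]3[C@@H]4C2(C)C | intermediate
18 | (S)-2-methylbutanoic acid | CC[C@H](C)C(=O)O | starting material
19 | (1R,2R,4S,5S,7S,8R)-5-hydroxy-2,6,6,9-tetramethyl-11-oxotricyclo[5.4.0.0^2,8]undec-9-en-4-yl (2S)-2-methylbutanoate | O[C@@H]1[C@@H](OC(=O)[C@@H](C)CC)C[C@@]2(C)[C@@H]3C(=O)C=C(C)[C@H]2[C@@H]3C1(C)C | intermediate
20 | angelic acid, (Z)-2-methylbut-2-enoic acid | C/C=C(/C)C(=O)O | starting material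
21 | angelic 2,4,6-trichlorobenzoic anhydride (not isolated) | C/C=C(/C)C(=O)OC(=O)c1c(Cl)cc(Cl)cc1Cl | intermediate
22 | CNP0323606.1: 7-angeloyloxy-8-[(S)-2-methylbutanoyloxy]longipin-2-en-1-one, (1R,2R,4S,5S,7S,8R)-2,6,6,9-tetramethyl-4-{[(2S)-2-methylbutanoyl]oxy}-11-oxotricyclo[5.4.0.0^2,8]undec-9-en-5-yl (2Z)-2-methylbut-2-enoate | C/C=C(/C)C(=O)O[C@@H]1[C@@H](OC(=O)[C@@H](C)CC)C[C@@]2(C)[C@@H]3C(=O)C=C(C)[C@H]2[C@@H]3C1(C)C | target

**Step count**
Total steps: 14. Longest linear sequence: 13 (steps 1, 2, 4–14; step 3 makes the second fragment).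

**Steps most likely to fail, with fallbacks**

Step 7 (closure of the 11-membered ring). If the dilute aldol condensation gives mainly oligomers, the ring is closed by a samarium Reformatsky reaction. The fallback sets out from 8. LDA (2.2 equiv) and TMSCl at −78 °C give the bis-silyl derivative F1 (kinetic enol ether of the methyl ketone plus silyl ether). NBS, then mild acidic methanol, gives the bromomethyl ketone F2, and Dess–Martin oxidation gives the bromo keto aldehyde F3. SmI2 (2.2 equiv, THF, −78 °C, 2 mM) then closes the ring to aldol 10, now isolated. Mesylation to the mesylate F4 and treatment with DBU rejoin the route at 11.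

Step 8 (transannular two-bond closure). If the Lewis acid gives hydrogen-shift or elimination products, or low ee, the cation is generated Gassman-style from a chiral ketal. The fallback sets out from 11. The bis-trimethylsilyl ether of (2R,3R)-butane-2,3-diol with catalytic TMSOTf at −78 °C gives the (2R,3R)-butane-2,3-diol ketal F5. Triflic acid (10 mol %, CH2Cl2, −78 °C) ionises it to the tethered alkoxyallyl cation, which undergoes the same f1–f6/f2–f7 closure and recloses to the tricyclic ketal F6; the auxiliary biases the face and the diastereomers are separable. PPTS in aqueous acetone rejoins the route at 13.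

Step 12 (face of the epoxide). The two alkene faces differ only through the catalyst, so selectivity may be low. The fallback sets out from 16. mCPBA with NaHCO3 and no catalyst gives 17 together with the diastereomeric epoxide F7 in roughly equal amounts, and the two are separated by chromatography. F7 is deoxygenated stereospecifically back to 16 with triphenylphosphine selenide and trifluoroacetic acid and recycled, and the route is rejoined at 17.

**Further compounds**
F1 | step 7 | (5E,8Z)-6,10,10-trimethyl-2,11-bis(trimethylsilyloxy)undeca-1,5,8-triene | C=C(O[Si](C)(C)C)CC/C=C(\C)C/C=C\C(C)(C)CO[Si](C)(C)C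
F2 | step 7 | (5E,8Z)-1-bromo-11-hydroxy-6,10,10-trimethylundeca-5,8-dien-2-one | BrCC(=O)CC/C=C(\C)C/C=C\C(C)(C)CO
F3 | step 7 | (3Z,6E)-11-bromo-2,2,6-trimethyl-10-oxoundeca-3,6-dienal | BrCC(=O)CC/C=C(\C)C/C=C\C(C)(C)C=O
F4 | step 7 | (5Z,8E)-4,4,8-trimethyl-1-oxocycloundeca-5,8-dien-3-yl methanesulfonate | O=C1CC(OS(C)(=O)=O)C(C)(C)/C=C\C/C(C)=C/CC1
F5 | step 8 | (2R,3R)-butane-2,3-diyl ketal of 11 | C[C@@H]1[C@@H](C)OC2(O1)/C=C/C(C)(C)/C=C\C/C(C)=C/CC2
F6 | step 8 | (2R,3R)-butane-2,3-diyl ketal of 13 | C1=CC[C@@]2(C)[C@@H]3CCC4(O[C@H](C)[C@@H](C)O4)[C@H]2[C@@H]3C1(C)C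
F7 | step 12 | (1R,2R,4S,5R,7S,8R)-4,5-epoxy-2,6,6,9-tetramethyltricyclo[5.4.0.0^2,8]undec-9-en-11-one | O1[C@H]2[C@@H]1C[C@@]3(C)[C@@H]4C(=O)C=C(C)[C@H]3[C@@H]4C2(C)C
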